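Charged with twice the protic impurity of the eta run, the delta run read highest at 15.4 % against 15.8 % for eta, a gap of 0.4 percentage points when each reading is good to 0.3 points.

common to all: starting material 2.0 × 10⁻⁴ M

| charge | partner | protic impurity | remark | time |
|---|---|---|---|---|
| eta | 0.26 mM | 0.0067 mM | run made earlier |  |
| delta | 0.26 mM | 0.015 mM | run made earlier |  |
| flask | 0.260 mM | 0.0100 mM |  | 20 min |

- eta (time / min: target / %): 0.167: 12.8; 0.250: 15.7; 0.500: 15.8; 1.33: 12.1; 2.50: 11.4; 6.00: 11.6; 12.0: 12.0
- delta (time / min: target / %): 0.167: 12.5; 0.250: 15.4; 0.500: 14.9; 1.33: 12.0; 2.50: 11.4; 6.00: 11.0; 12.0: 11.4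

(scatter of a reading: 0.3 percentage points)



* time up to 20 min at which target stands highest
* the amount of target, in percent of the starting material charged, at that time

I compared the level of target late on with the level at the top of the curve, in both runs. The last 3 readings of both runs, from 2.50 min onward, average 11.5 %, and the two highest readings average 15.6 %, so their quotient was 0.735, and this is the late-to-top ratio: the late level of target as a fraction of the highest readings, a ratio of two levels and not the chance that any one molecule stays target. That late level stands lower than the top, and the flask's c(protic impurity) of 0.0100 mM lies between those of the two runs, so I looked for the flask's highest point early rather than at 20 min.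

The weak link was the top itself, since the readings at 0.250 min and 0.500 min straddle it and the curve rises above them. I committed to 16.3 % at 0.35 min, holding that “the early peak remains the maximum”.

The flask gave 16.3 % at 0.352 min.

    starting material → open intermediate (k = 0.0420 s⁻¹)
    partner → second intermediate (k = 1.00 s⁻¹)
    open intermediate + second intermediate → target (k = 2000 L mol⁻¹ s⁻¹)
    2 second intermediate → homo product (k = 1000 L mol⁻¹ s⁻¹)
    starting material + protic impurity → quenched substrate (k = 33000 L mol⁻¹ s⁻¹)
    target ⇌ isomer of the product (K = 1.20, k = 0.0360 s⁻¹)
    second intermediate → decomposed reagent (k = 0.0230 s⁻¹)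

The relaxation half-life of target and isomer of the product, 0.175 min, is short against 20 min, and at 20.0 min this flask held 11.6 % of target beside 13.9 % of isomer. The late-to-top ratio turns its 16.3 % into 12.0 %, to set beside that 11.6 %. The neighbour with c(partner) of 1.0 × 10⁻⁴ M, where partner was the limiting reagent at 0.500 equiv and 0 % of it was left, topped at 12.1 %; the ratio turns that into 8.89 %, and that neighbour stood at 8.38 % of target at 20.0 min.

The runs are calculated for an exercise; noise was put on by code.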